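The pitfall in this flask is to take the solid's first hours as its pace.

| flask | solid substrate | coupling partner | remark | time |
|---|---|---|---|---|
| dusk | 0.20 M | 0.18 M | run made earlier |  |
| summer | 0.20 M | 0.72 M | run made earlier |  |
| noon | 0.40 M | 0.36 M | run made earlier |  |
| flask | 0.20 M | 0.360 M |  | 40 h |

- dusk (time / h: solid substrate / %, target / %): 3.00: 82.9, 1.0; 10.0: 54.9, 3.3; 15.0: 40.5, 4.4; 25.0: 15.1, 4.2; 40.0: 0, 3.5; 50.0: 0, 2.2
- summer (time / h: solid substrate / %, target / %): 3.00: 81.2, 3.8; 10.0: 40.7, 11.1; 15.0: 14.9, 13.7; 25.0: 0, 11.9; 40.0: 0, 6.0; 50.0: 0, 4.8
- noon (time / h: solid substrate / %, target / %): 4.00: 88.6, 1.2; 12.0: 67.2, 2.7; 20.0: 48.0, 2.9; 30.0: 28.5, 2.7; 50.0: 0, 3.8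

(readings scatter by 0.3 percentage points)

- a species is counted by the solid substrate in it: one side product A or side product B counts as two
- amounts and yields of target count crystals too
- given per volume of solution although it is solid: solid substrate, crystals
- the analysis behind the earlier runs scatters by 0.3 percentage points, standard deviation
- steps that have been proposed: solid substrate <-> dissolved substrate; dissolved substrate + coupling partner <-> target; dissolved substrate + target -> side product A; solid substrate + target -> side product B; crystals <-> target
- at the start none of the solid substrate is in solution
- what has only dissolved of solid substrate counts as not reacted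
- the reaction counts as stopped when no species that holds the solid substrate changes by six tenths of a point or more over the second half of the time

* which holds at 40 h: what has brought the reaction to rest, or that it has not come to rest (for what has run out or reacted, a solid counts together with what of it has only dissolved) (the coupling partner has run out first / all of the solid substrate has reacted / forward and back rates have come level / it is still moving)
* part of the solid substrate that has turned into other species by 40 h (what has only dissolved does not count)
* target at 40 h, in percent of the solid substrate charged
* side product A at 40 h, in percent of the solid substrate charged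
* amount of target if the flask were left three thousand times as long, in percent of the solid substrate charged

The decision for you: leave this flask for 40 h, or stop it earlier if target is what you want?

1. Early on, noon loses 0.0114 M h⁻¹ of solid and dusk 0.0114 M h⁻¹, though noon holds twice the solid. So the early loss reads as zero order in solid. At that pace, your 0.20 M clears in 17.5 h.

2. But the pace does not hold. Between its first and fourth readings, noon loses 0.00925 M h⁻¹, less than its early pace. Between their first and third readings, dusk loses 0.00707 M h⁻¹ and summer 0.0111 M h⁻¹. These two runs differ in partner, so between them the pace rises with partner. Your flask has noon's 0.36 M of partner, so I use noon's figure.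

3. Let t_c be the charge divided by that pace: 21.6 h. Let the clearing number N be t_c divided by the run time 0.541. The even case is N = 1, where the solid lasts just as long as the run. This flask sits well below it.

4. Once summer's solid reads zero, its target falls from 11.9% at 25.0 h to 4.8% at 50.0 h. Noon's solid first reads zero at its last reading, 50.0 h, so noon has no later reading to show such a fall. My decision: keep the charges and sample this flask near t_c.

The forecast answers "it is still moving", with conversion 96%, target 5%, side product A 50% and long-run target 0.05%, and says “the solid should vanish near 26 h”, a different figure from mine.

The flask at 40 h: it is still moving, conversion 92.5%, target 4.83%, side product A 65.2%; long-run target 0%.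

    solid substrate ⇌ dissolved substrate, rate k1*(cs1 - [dissolved substrate]) while solid is left; crystals form when [dissolved substrate] > cs1 (solubility = 0.0940 M, k = 0.146 h⁻¹)
    dissolved substrate + coupling partner ⇌ target (K = 2.70 M⁻¹, k = 0.416 M⁻¹ h⁻¹)
    dissolved substrate + target → side product A (k = 3.40 M⁻¹ h⁻¹)
    solid substrate + target → side product B (k = 1.20 M⁻¹ h⁻¹)
    crystals ⇌ target, rate k5*(cs5 - [target]) while solid is left; crystals form when [target] > cs5 (solubility = 37.0 mM, k = 0.974 h⁻¹)

At 20.0 h this flask holds 10.6% solid, where t_c gave 7.54%, and 8.19% target, against 4.83% at 40 h. It still holds 7.48% dissolved substrate at 40 h. This flask's conversion stands at 92.5% partly because of target's return to dissolved substrate and partner, acting together with the length of the run: without that return this flask converts 99.6%, and left ten times as long it converts 99.5%.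

With 0.80 M of solid, the same reckoning gives t_c = 86.5 h and N = 2.16, so about 53.8% of the solid should stand at 40 h. That neighbouring flask computes to 49.3% solid, with side product B at 34.0%, ahead of side product A at 8.67%.

All runs were computed on assumed constants.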